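**Retrosynthetic overview**

1. Target ⇒ allylic alcohol (Dess–Martin oxidation last) ⇒ Nozaki–Hiyama–Kishi union of a coumarinyloxyacetaldehyde with (R)-5-(2-bromoallyl)-3-methylfuran-2(5H)-one, cutting the bond between the ketone carbon and the methylidene-bearing carbon.
2. The bromoallyl furanone ⇒ acyclic (R)-6-bromohepta-1,2,6-trien-4-ol + CO: a Ru3(CO)12-catalysed cyclocarbonylation that closes the furanone between its carbonyl carbon C2 and the methyl-bearing C3.
3. Enabling feature: in the 3-methylfuran-2(5H)-one ring the array O1–C5H–C4H=C3–CH3 is an isomerised α-allenol C(OH)–CH=C=CH2; CO bound to the C5 oxygen supplies C2, the central allene carbon becomes C3 and the allene CH2 terminus becomes the C3 methyl.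
4. The allenol ⇒ Crabbé homologation of an (R)-propargylic alcohol ⇒ asymmetric transfer hydrogenation of a silyl ynone ⇒ Barbier 2-bromoallylation of 3-(trimethylsilyl)propynal.
5. Ring order: the two coumarin rings are bought intact; the furanone is the only ring built (step 6), and the two halves are joined afterwards.

Key step: step 6

Assumption: 7-hydroxy-8-methoxycoumarin is taken as a purchasable natural-product building block, so its 7-OH/8-OMe pattern needs no regioselective methylation.

**Route**

Step 1
Reactants: 1 3-(trimethylsilyl)prop-2-ynal; 2 2,3-dibromoprop-1-ene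
Product: 4 rac-5-bromo-1-(trimethylsilyl)hex-5-en-1-yn-3-ol, via 2-bromoallylindium dibromide 3 (not isolated)
Conditions: In powder, THF–H2O (1:1), rt
Reagents that add atoms: none
Why: Indium-mediated Barbier allylation: the metal inserts only into the allylic C–Br bond of 2, and the organoindium species (drawn as the dibromide 3) adds in the 1,2 sense to the unhindered ynal in aqueous THF, where 2-haloallyl reagents are known not to eliminate to allene, giving the racemic carbinol whose configuration is set in step 3.

Step 2
Reactants: 4 rac-5-bromo-1-(trimethylsilyl)hex-5-en-1-yn-3-ol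
Product: 5 5-bromo-1-(trimethylsilyl)hex-5-en-1-yn-3-one
Conditions: Dess–Martin periodinane, CH2Cl2, 0 °C to rt
Reagents that add atoms: none
Why: Dess–Martin oxidation of a secondary propargylic alcohol runs cold and without base, which should leave the doubly activated CH2 between the ynone and the bromo-olefin unenolised.

Step 3
Reactants: 5 5-bromo-1-(trimethylsilyl)hex-5-en-1-yn-3-one
Product: 6 (3R)-5-bromo-1-(trimethylsilyl)hex-5-en-1-yn-3-ol
Conditions: Ru[(R,R)-TsDPEN](p-cymene) (2 mol %, preformed 16-electron amido complex), i-PrOH, rt
Reagents that add atoms: none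
Why: Noyori asymmetric transfer hydrogenation of an α,β-acetylenic ketone under base-free conditions: in the six-membered outer-sphere transition state the alkynyl group takes the place that the aryl group takes with aryl ketones, so the (R,R)-catalyst should deliver hydride to the face that gives the (R)-carbinol, the stereocentre that becomes C5 of the furanone, while the C≡C, C=C and C–Br bonds are not reduced.

Step 4
Reactants: 6 (3R)-5-bromo-1-(trimethylsilyl)hex-5-en-1-yn-3-ol
Product: 7 (3R)-5-bromohex-5-en-1-yn-3-ol
Conditions: K2CO3 (0.2 equiv), MeOH, 0 °C to rt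
Reagents that add atoms: none
Why: Base-catalysed methanolysis of the alkynyl C–Si bond (protodesilylation) frees the terminal alkyne needed for step 5 without touching the carbinol centre or the vinylic bromide.

Step 5
Reactants: 7 (3R)-5-bromohex-5-en-1-yn-3-ol
Product: 9 (4R)-6-bromohepta-1,2,6-trien-4-ol, via Mannich base 8 (not isolated)
Conditions: (CH2O)n, CuI (0.5 equiv), Cy2NH, dioxane, reflux
Reagents that add atoms: paraformaldehyde (as formaldehyde), C=O
Why: Crabbé homologation in its CuI/Cy2NH form: a copper acetylide Mannich reaction with formaldehyde gives propargylic amine 8, which on heating transfers a hydride from an N-cyclohexyl C–H to the alkyne and fragments to the terminal allene and an imine, a sequence that tolerates the free hydroxyl and does not involve the stereocentre.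

Step 6
Reactants: 9 (4R)-6-bromohepta-1,2,6-trien-4-ol
Product: 10 (5R)-5-(2-bromoprop-2-en-1-yl)-3-methylfuran-2(5H)-one
Conditions: Ru3(CO)12 (2 mol %), CO (10 atm), Et3N (2 equiv), dioxane, 100 °C
Reagents that add atoms: carbon monoxide, [C-]#[O+]
Why: This is the ruthenium-carbonyl-catalysed cyclocarbonylation of an α-allenol, a known route to 3-methylfuran-2(5H)-ones: amine-assisted O–H addition to zerovalent ruthenium and CO insertion into the Ru–O bond give a catalyst-bound alkoxycarbonyl hydride, whose acyl carbon adds by syn migratory insertion to the central allene carbon, closing the ring at the C2–C3 bond and leaving a π-allyl hydride; C–H reductive elimination at the allene terminus then turns the former =CH2 into the C3 methyl and places the double bond at C3=C4. The five-membered ring closes in a 5-exo sense with respect to the terminal C=C of the allene (attack at the central carbon), whereas attack at the terminus would give a six-membered lactone and forfeit the π-allyl. No new stereocentre is formed: C5 is the carbinol carbon of 9, at which no bond is made or broken, so the (R) configuration from step 3 is carried through. The step needs chemoselectivity for the allene over the 2-bromoalkene and its vinylic C–Br bond, which the far higher insertion reactivity of the cumulated diene and the phosphine-free ruthenium carbonyl should secure, and hydride return to the CH2 terminus, which the conjugated endocyclic trisubstituted alkene favours. Only a modest amount of Et3N and a short reaction time are used so that the γ-proton at C5 of the product is not abstracted.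

Step 7
Reactants: 11 7-hydroxy-8-methoxy-2H-chromen-2-one
Product: 12 7-(2,2-diethoxyethoxy)-8-methoxy-2H-chromen-2-one
Conditions: BrCH2CH(OEt)2, K2CO3, KI (cat.), DMF, 110 °C
Reagents that add atoms: bromoacetaldehyde diethyl acetal, CCOC(CBr)OCC
Why: Williamson ether synthesis: the 7-OH, acidified by conjugation with the pyranone carbonyl, is deprotonated by carbonate and displaces bromide from the primary alkyl bromide under iodide catalysis, and it is the only nucleophilic site in 11.

Step 8
Reactants: 12 7-(2,2-diethoxyethoxy)-8-methoxy-2H-chromen-2-one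
Product: 13 2-[(8-methoxy-2-oxo-2H-chromen-7-yl)oxy]acetaldehyde
Conditions: 2 M aq. HCl, THF, 50 °C
Reagents that add atoms: water, O
Why: Acid-catalysed acetal hydrolysis releases the aryloxyacetaldehyde, while the aryl ethers and the coumarin lactone are stable to dilute aqueous acid.

Step 9
Reactants: 10 (5R)-5-(2-bromoprop-2-en-1-yl)-3-methylfuran-2(5H)-one; 13 2-[(8-methoxy-2-oxo-2H-chromen-7-yl)oxy]acetaldehyde
Product: 15 7-({2-hydroxy-3-methylidene-4-[(2R)-4-methyl-5-oxo-2,5-dihydrofuran-2-yl]butyl}oxy)-8-methoxy-2H-chromen-2-one (both carbinol epimers), via alkenylchromium dichloride 14 (not isolated)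
Conditions: CrCl2 (4 equiv), NiCl2 (2 mol %), degassed DMF, rt
Reagents that add atoms: none
Why: Nozaki–Hiyama–Kishi reaction: zerovalent nickel inserts into the vinylic C–Br bond, transmetalation to trivalent chromium gives alkenylchromium 14, which adds only to the aldehyde and leaves the butenolide and the coumarin lactone untouched; the new carbinol centre is not controlled and need not be, since it is oxidised in step 10.

Step 10
Reactants: 15 7-({2-hydroxy-3-methylidene-4-[(2R)-4-methyl-5-oxo-2,5-dihydrofuran-2-yl]butyl}oxy)-8-methoxy-2H-chromen-2-one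
Product: 16 7-({3-methylidene-4-[(2R)-4-methyl-5-oxo-2,5-dihydrofuran-2-yl]-2-oxobutyl}oxy)-8-methoxy-2H-chromen-2-one (CNP0262059.1)
Conditions: Dess–Martin periodinane, CH2Cl2, 0 °C to rt
Reagents that add atoms: none
Why: Dess–Martin oxidation of the secondary allylic alcohol gives the α-methylene ketone under neutral conditions that should neither epimerise C5 of the furanone nor add nucleophiles to the new enone.

**Compound list**

1 | 3-(trimethylsilyl)prop-2-ynal | C[Si](C)(C)C#CC=O | starting material
2 | 2,3-dibromoprop-1-ene | C=C(Br)CBr | starting material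
3 | (2-bromoprop-2-en-1-yl)indium dibromide (organoindium species, drawn as the dibromide) | C=C(Br)C[In](Br)Br | intermediate
4 | rac-5-bromo-1-(trimethylsilyl)hex-5-en-1-yn-3-ol | C[Si](C)(C)C#CC(O)CC(Br)=C | intermediate
5 | 5-bromo-1-(trimethylsilyl)hex-5-en-1-yn-3-one | C[Si](C)(C)C#CC(=O)CC(Br)=C | intermediate
6 | (3R)-5-bromo-1-(trimethylsilyl)hex-5-en-1-yn-3-ol | C[Si](C)(C)C#C[C@H](O)CC(Br)=C | intermediate
7 | (3R)-5-bromohex-5-en-1-yn-3-ol | C#C[C@H](O)CC(Br)=C | intermediate
8 | (4R)-6-bromo-1-(dicyclohexylamino)hept-6-en-2-yn-4-ol | C=C(Br)C[C@@H](O)C#CCN(C1CCCCC1)C1CCCCC1 | intermediate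
9 | (4R)-6-bromohepta-1,2,6-trien-4-ol | C=C=C[C@H](O)CC(Br)=C | intermediate
10 | (5R)-5-(2-bromoprop-2-en-1-yl)-3-methylfuran-2(5H)-one | C=C(Br)C[C@@H]1C=C(C)C(=O)O1 | intermediate
11 | 7-hydroxy-8-methoxy-2H-chromen-2-one | Oc1ccc2ccc(=O)oc2c1OC | starting material
12 | 7-(2,2-diethoxyethoxy)-8-methoxy-2H-chromen-2-one | CCOC(COc1ccc2ccc(=O)oc2c1OC)OCC | intermediate
13 | 2-[(8-methoxy-2-oxo-2H-chromen-7-yl)oxy]acetaldehyde | O=CCOc1ccc2ccc(=O)oc2c1OC | intermediate
14 | {3-[(2R)-4-methyl-5-oxo-2,5-dihydrofuran-2-yl]prop-1-en-2-yl}chromium dichloride | C=C([Cr](Cl)Cl)C[C@@H]1C=C(C)C(=O)O1 | intermediate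
15 | 7-({2-hydroxy-3-methylidene-4-[(2R)-4-methyl-5-oxo-2,5-dihydrofuran-2-yl]butyl}oxy)-8-methoxy-2H-chromen-2-one (both carbinol epimers) | C=C(C[C@@H]1C=C(C)C(=O)O1)C(O)COc1ccc2ccc(=O)oc2c1OC | intermediate
16 | 7-({3-methylidene-4-[(2R)-4-methyl-5-oxo-2,5-dihydrofuran-2-yl]-2-oxobutyl}oxy)-8-methoxy-2H-chromen-2-one | C=C(C[C@@H]1C=C(C)C(=O)O1)C(=O)COc1ccc2ccc(=O)oc2c1OC | target

**Step count**

Total steps: 10. Longest linear sequence: 8 (steps 1–6, 9 and 10).

**Steps most likely to fail**

Step 6. Oxidative addition of the vinylic C–Br bond to low-valent ruthenium under CO, or amine-induced removal of the γ-proton that erodes the C5 configuration, may compete with the cyclocarbonylation. The fallback sets out from alkynol 7 and gives up the carbonylative closure for a metathesis closure of the same ring. Semihydrogenation (H2, Lindlar catalyst Pd/CaCO3 poisoned with Pb(OAc)2, quinoline, EtOAc) should give (3R)-5-bromohexa-1,5-dien-3-ol F1. Acylation with methacryloyl chloride (Et3N, DMAP, CH2Cl2, 0 °C) should give (3R)-5-bromohexa-1,5-dien-3-yl 2-methylprop-2-enoate F2. Ring-closing metathesis between the vinyl group and the methacrylate (second-generation Grubbs catalyst, toluene, 80 °C), with loss of ethene, should then give furanone 10, where the route is rejoined. The 1,1-disubstituted bromo-olefin is expected to stay out of the metathesis, and neither base nor CO is involved. Steps 5 and 6 are replaced.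

Step 9. Sluggish insertion of nickel into the 2-bromoalkene may let reduction or pinacol-type consumption of the aldehyde by divalent chromium outrun the coupling. The fallback sets out from 10 and 13 and uses an acylative Stille coupling that reaches the ketone oxidation level directly. Pinnick oxidation of 13 (NaClO2, NaH2PO4, 2-methylbut-2-ene, t-BuOH–H2O) should give 2-[(8-methoxy-2-oxo-2H-chromen-7-yl)oxy]acetic acid F3, which oxalyl chloride (cat. DMF, CH2Cl2) converts into 2-[(8-methoxy-2-oxo-2H-chromen-7-yl)oxy]acetyl chloride F4. Bromide 10 is stannylated (Me3SnSnMe3, Pd(PPh3)4, toluene, 90 °C) to (5R)-3-methyl-5-[2-(trimethylstannyl)prop-2-en-1-yl]furan-2(5H)-one F5. Coupling of F5 with F4 (Pd2(dba)3, P(2-furyl)3, THF, 50 °C) should give target 16 directly, so steps 9 and 10 are both replaced.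

Step 3. Prototropic migration of the bromo-olefin into conjugation in ynone 5 (during step 2 or on the basic amido-ruthenium catalyst) and incomplete enantioselection may lower yield and optical purity. The fallback sets out from racemic alcohol 4 and avoids the ynone altogether by an enzymatic kinetic resolution. Methanolysis (K2CO3, MeOH) gives rac-5-bromohex-5-en-1-yn-3-ol F6. A lipase (immobilised Candida antarctica lipase B, vinyl acetate, MTBE, rt) should, by Kazlauskas' rule with the slim ethynyl group in the medium pocket, acylate the (S)-alcohol to (3S)-5-bromohex-5-en-1-yn-3-yl acetate F7 and leave the (R)-alcohol 7. Compound 7 is separated by chromatography after slightly more than half conversion and rejoins the route at step 5. At most half of the material is used, and the configuration would have to be confirmed by Mosher ester analysis.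

**Further compounds**

F1 | step 6 | (3R)-5-bromohexa-1,5-dien-3-ol | C=C[C@H](O)CC(Br)=C
F2 | step 6 | (3R)-5-bromohexa-1,5-dien-3-yl 2-methylprop-2-enoate | C=C[C@H](OC(=O)C(C)=C)CC(Br)=C
F3 | step 9 | 2-[(8-methoxy-2-oxo-2H-chromen-7-yl)oxy]acetic acid | OC(=O)COc1ccc2ccc(=O)oc2c1OC
F4 | step 9 | 2-[(8-methoxy-2-oxo-2H-chromen-7-yl)oxy]acetyl chloride | ClC(=O)COc1ccc2ccc(=O)oc2c1OC
F5 | step 9 | (5R)-3-methyl-5-[2-(trimethylstannyl)prop-2-en-1-yl]furan-2(5H)-one | C=C(C[C@@H]1C=C(C)C(=O)O1)[Sn](C)(C)C
F6 | step 3 | rac-5-bromohex-5-en-1-yn-3-ol | C#CC(O)CC(Br)=C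
F7 | step 3 | (3S)-5-bromohex-5-en-1-yn-3-yl acetate | C#C[C@@H](OC(C)=O)CC(Br)=C
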